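The seven-membered ring (C3a, C4–C8, C8a) is cut at C3a–C4 and C8–C8a, giving cyclopentane-1,3-dione (C4–C8) and a cyclopentenyl ester with the C3a=C8a double bond. The feature exploited is the cis pair of adjacent, fully substituted ring-fusion carbons, C3a (oxygen) and C8a (methyl), with the C7 oxygen two bonds from C8a. A de Mayo photocycloaddition with retro-aldol opening inserts the olefin into the dione: one operation closes the seven-membered ring, forms both bonds and sets both centres anti to the C3 isopropyl group. The precursor is the (R)-enol pivalate 8 of 2-isopropyl-5-methylcyclopentanone from (S)-limonene; pivalate is chosen over acetate because it cannot enolise or migrate in later base steps.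

Key step: step 6

Locants: the azulene numbering of the target is used for all bicyclic compounds and for the atoms of 8 and 9 that enter the bicycle (C3 isopropyl, C3a ring-fusion oxygen, C8a angular methyl, C6 methyl carbinol, C7 ester). β is the face of the C8a methyl group, α the opposite face.
Assumption: commercial (S)-(−)-limonene of high enantiomeric purity is used; its stereocentre becomes C3, is never epimerisable on the way and controls all other centres.

Step 1
Reactants: 1 (S)-limonene
Product: 2 (S)-p-menth-1-ene
Conditions: H2 (1 atm, stopped after 1.0 equiv), PtO2 (cat.), EtOH, rt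
Reagents that add atoms: none
Why: Chemoselective heterogeneous hydrogenation: the unhindered 1,1-disubstituted isopropenyl double bond is saturated much faster than the trisubstituted ring olefin, and the stereocentre is not touched.

Step 2
Reactants: 2 (S)-p-menth-1-ene
Product: 4 (S)-3-isopropyl-6-oxoheptanal, via ozonide 3 (not isolated)
Conditions: O3, CH2Cl2, −78 °C; then Me2S, −78 °C → rt
Reagents that add atoms: ozone, [O-][O+]=O
Why: Ozonolysis with reductive work-up cleaves the only double bond to a methyl ketone and an aldehyde without involving the stereocentre.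

Step 3
Reactants: 4 (S)-3-isopropyl-6-oxoheptanal
Product: 5 (5R)-5-isopropyl-2-methylcyclopent-1-ene-1-carbaldehyde
Conditions: piperidine (cat.), AcOH (cat.), toluene, reflux, Dean–Stark trap
Reagents that add atoms: none
Why: Amine-catalysed intramolecular aldol condensation: the enamine of the aldehyde attacks the methyl ketone in a five-membered closure and dehydration gives the tetrasubstituted conjugated enal, while the stereocentre carries no acidic hydrogen and is kept.

Step 4
Reactants: 5 (5R)-5-isopropyl-2-methylcyclopent-1-ene-1-carbaldehyde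
Product: 6 (5R)-5-isopropyl-2-methylcyclopent-1-en-1-yl formate
Conditions: 30% aq. H2O2, (2-O2NC6H4Se)2 (cat.), CH2Cl2, rt
Reagents that add atoms: hydrogen peroxide, OO
Why: Baeyer–Villiger oxidation of an α,β-unsaturated aldehyde by the areneseleninic peracid formed in the flask: the alkenyl group migrates in preference to hydrogen, so the enol formate keeps the double bond at C1=C2, and this oxidant should not epoxidise the product.

Step 5
Reactants: 6 (5R)-5-isopropyl-2-methylcyclopent-1-en-1-yl formate
Product: 8 (5R)-5-isopropyl-2-methylcyclopent-1-en-1-yl pivalate, via lithium enolate 7 (not isolated)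
Conditions: MeLi (2.0 equiv), THF, −78 → 0 °C (6 added to MeLi); then t-BuCOCl (2.2 equiv), DMPU, −78 °C → rt
Reagents that add atoms: pivaloyl chloride, CC(C)(C)C(=O)Cl
Why: Organolithium cleavage of an enol ester followed by O-acylation of the enolate: MeLi removes the formyl group (the second equivalent turns the acetaldehyde formed into isopropoxide), the lithium enolate stays at C1=C2 because no proton source is present, and the hindered tetrasubstituted enolate is acylated on oxygen, so C5 keeps its configuration.

Step 6
Reactants: 8 (5R)-5-isopropyl-2-methylcyclopent-1-en-1-yl pivalate; 9 cyclopentane-1,3-dione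
Product: 11 (3R,3aS,8aR)-3-isopropyl-8a-methyl-4,7-dioxodecahydroazulen-3a-yl pivalate, via cyclobutanol photoadduct 10 (not isolated)
Conditions: hν (medium-pressure Hg lamp, Pyrex filter, λ ≥ 300 nm), MeCN, degassed, 10 °C; 9 (3 equiv) added in portions
Reagents that add atoms: none
Why: The excited enol of 9 (a 3-hydroxycyclopent-2-enone chromophore) adds stepwise through a 1,4-biradical across C3a=C8a of 8, and cyclobutanol 10, a β-hydroxy ketone locked in a four-membered ring, relieves its strain at once by retro-aldol cleavage of C4–C8; this is the de Mayo reaction of a cyclic 1,3-dione, here with an enol ester as the olefin. The seven-membered ring is therefore closed by ring expansion and not by end-to-end cyclisation: an intermolecular [2+2] cycloaddition forms C3a–C4 and C8–C8a (the transient cyclobutane closing by biradical recombination), and the fragmentation merges the four-membered ring with the five-membered dione ring into the cycloheptane-4,7-dione. C3a and C8a are set together: a four-membered ring cannot bridge the two faces of the cyclopentene, so oxygen and methyl must end up cis, and the dione should approach the face opposite the isopropyl group on C3, the carbon next to C3a, which leaves pivalate and methyl on the isopropyl (β) face. The step needs head-to-tail orientation, which the donor oxygen on C3a should secure because donor-substituted olefin carbons bond to the oxygen-bearing β-carbon of the excited enone (C4), and it needs anti facial selectivity, which the adjacent isopropyl group should secure. The configuration of 10 at C4 and C8 is of no account, since C4 becomes a carbonyl and C8 a methylene group, and the pivalate neither absorbs above 300 nm nor reacts with the acidic dione.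

Step 7
Reactants: 11 (3R,3aS,8aR)-3-isopropyl-8a-methyl-4,7-dioxodecahydroazulen-3a-yl pivalate
Product: 12 (3R,3aS,8aR)-7,7-(ethylenedioxy)-3-isopropyl-8a-methyl-4-oxodecahydroazulen-3a-yl pivalate
Conditions: HOCH2CH2OH, pyridinium p-toluenesulfonate (cat.), toluene, reflux, Dean–Stark trap
Reagents that add atoms: ethylene glycol, OCCO
Why: Acid-catalysed ketalisation is chemoselective for the open C7 ketone, because the C4 carbonyl is buried next to the fully substituted C3a that carries the pivalate.

Step 8
Reactants: 12 (3R,3aS,8aR)-7,7-(ethylenedioxy)-3-isopropyl-8a-methyl-4-oxodecahydroazulen-3a-yl pivalate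
Product: 14 C4 enol triflate of 12 (C4=C5 double bond), via potassium enolate 13 (not isolated)
Conditions: KN(SiMe3)2, THF, −78 °C; then PhNTf2, −78 → 0 °C
Reagents that add atoms: N-phenylbis(trifluoromethanesulfonimide), O=S(=O)(N(c1ccccc1)S(=O)(=O)C(F)(F)F)C(F)(F)F
Why: Enol triflate formation: the C4 ketone can enolise only towards C5, the pivalate has no α-hydrogen, and O-sulfonylation of the potassium enolate gives a single vinyl triflate.

Step 9
Reactants: 14 C4 enol triflate of 12
Product: 15 (3R,3aS,8aR)-7,7-(ethylenedioxy)-3-isopropyl-8a-methyldecahydroazulen-3a-yl pivalate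
Conditions: H2 (3 atm), PtO2, NaHCO3, EtOH, rt
Reagents that add atoms: none
Why: Hydrogenolysis and hydrogenation of an enol triflate over PtO2, a known way to deoxygenate a ketone, removes the C4 oxygen and saturates C4=C5; no zerovalent palladium is present that could ionise the allylic pivalate, and NaHCO3 takes up the triflic acid so that the ketal survives.

Step 10
Reactants: 15 (3R,3aS,8aR)-7,7-(ethylenedioxy)-3-isopropyl-8a-methyldecahydroazulen-3a-yl pivalate
Product: 16 (3R,3aS,8aR)-3-isopropyl-8a-methyl-7-oxodecahydroazulen-3a-yl pivalate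
Conditions: 1 M HCl, THF, rt
Reagents that add atoms: water, O
Why: Acid hydrolysis of the dioxolane frees the C7 ketone, and the hindered tertiary pivalate is stable to dilute aqueous acid.

Step 11
Reactants: 16 (3R,3aS,8aR)-3-isopropyl-8a-methyl-7-oxodecahydroazulen-3a-yl pivalate
Product: 18 (3R,3aS,8aR)-3-isopropyl-6,8a-dimethyl-7-oxodecahydroazulen-3a-yl pivalate as a mixture of C6 epimers, via lithium enolate 17 (not isolated)
Conditions: LiN(i-Pr)2 (1.05 equiv), THF, −78 °C; then MeI, −78 → −30 °C
Reagents that add atoms: iodomethane, CI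
Why: Kinetic enolate alkylation: the amide base should remove a proton from C6, the α-methylene remote from the quaternary C8a (C8 is neopentyl and screened), and MeI methylates that enolate on carbon; the C6 configuration is irrelevant because C6 becomes trigonal again in step 12.

Step 12
Reactants: 18 (3R,3aS,8aR)-3-isopropyl-6,8a-dimethyl-7-oxodecahydroazulen-3a-yl pivalate (C6 epimers)
Product: 19 trimethylsilyl enol ether of 18 with the C6=C7 double bond
Conditions: Me3SiOTf, Et3N, CH2Cl2, 0 °C → rt
Reagents that add atoms: trimethylsilyl trifluoromethanesulfonate, C[Si](C)(C)OS(=O)(=O)C(F)(F)F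
Why: Amine-mediated silyl enol ether formation is reversible and should settle on the more substituted C6=C7 isomer, since the alternative C7=C8 double bond would sit against the quaternary C8a.

Step 13
Reactants: 19 trimethylsilyl enol ether of 18 (C6=C7)
Product: 22 (3R,3aS,6R,8aR)-6-hydroxy-3-isopropyl-6,8a-dimethyl-7-oxodecahydroazulen-3a-yl pivalate, via silyloxy epoxide 20 (not isolated), via silyloxy ketone 21 (not isolated)
Conditions: mCPBA, NaHCO3, CH2Cl2, −20 → 0 °C; then 1 M HCl, THF, rt
Reagents that add atoms: 3-chloroperoxybenzoic acid (mCPBA), OOC(=O)c1cccc(Cl)c1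
Why: Rubottom oxidation: the peracid should epoxidise the electron-rich enol ether from the α face, because the β face of the seven-membered ring is lined by the C8a methyl and the C3a pivalate; epoxide 20 opens with 1,4-silyl shift to 21, and dilute acid removes the silyl group, so C6 receives its hydroxyl α and keeps its methyl β.

Step 14
Reactants: 22 (3R,3aS,6R,8aR)-6-hydroxy-3-isopropyl-6,8a-dimethyl-7-oxodecahydroazulen-3a-yl pivalate
Product: 23 (3R,3aS,6R,7R,8aR)-6,7-dihydroxy-3-isopropyl-6,8a-dimethyldecahydroazulen-3a-yl pivalate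
Conditions: Me4NBH(OAc)3, MeCN/AcOH (1:1), −30 → 0 °C
Reagents that add atoms: none
Why: Hydroxyl-directed (Evans–Saksena) reduction: the C6 hydroxyl binds boron and delivers hydride within the molecule to its own α face of the C7 carbonyl, so the new C7 hydroxyl is β and trans to the C6 hydroxyl, and the reagent leaves the ester alone.

Step 15
Reactants: 23 (3R,3aS,6R,7R,8aR)-6,7-dihydroxy-3-isopropyl-6,8a-dimethyldecahydroazulen-3a-yl pivalate
Product: 24 (3R,3aS,6R,7R,8aR)-3-isopropyl-6,8a-dimethyldecahydroazulene-3a,6,7-triol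
Conditions: LiAlH4 (excess), THF, 0 °C → reflux; aqueous work-up
Reagents that add atoms: none
Why: Reduction of an ester with LiAlH4: the small hydride reaches even the hindered tertiary pivalate and frees the C3a alcohol without touching a stereocentre.

Step 16
Reactants: 24 (3R,3aS,6R,7R,8aR)-3-isopropyl-6,8a-dimethyldecahydroazulene-3a,6,7-triol; 25 4-methoxybenzoyl chloride
Product: 26 (3R,3aS,6R,7R,8aR)-3a,6-dihydroxy-3-isopropyl-6,8a-dimethyldecahydroazulen-7-yl 4-methoxybenzoate
Conditions: pyridine, 4-(dimethylamino)pyridine (cat.), CH2Cl2, 0 °C → rt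
Reagents that add atoms: none
Why: Amine-catalysed O-acylation with an acid chloride takes place only at the single secondary hydroxyl (C7), because the tertiary hydroxyls at C3a and C6 do not react under these mild conditions.

Compound list
1 | (S)-limonene, (4S)-1-methyl-4-(prop-1-en-2-yl)cyclohex-1-ene | CC1=CC[C@H](CC1)C(C)=C | starting material
2 | (S)-p-menth-1-ene, (4S)-4-isopropyl-1-methylcyclohex-1-ene | CC1=CC[C@H](CC1)C(C)C | intermediate
3 | ozonide of 2, (4S)-4-isopropyl-1-methyl-7,8,9-trioxabicyclo[4.2.1]nonane, both bridgehead diastereomers, not isolated | CC12CC[C@H](C(C)C)CC(OO1)O2 | intermediate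
4 | (3S)-3-isopropyl-6-oxoheptanal | O=CC[C@H](CCC(C)=O)C(C)C | intermediate
5 | (5R)-5-isopropyl-2-methylcyclopent-1-ene-1-carbaldehyde | O=CC1=C(C)CC[C@@H]1C(C)C | intermediate
6 | (5R)-5-isopropyl-2-methylcyclopent-1-en-1-yl formate | O=COC1=C(C)CC[C@@H]1C(C)C | intermediate
7 | lithium (5R)-5-isopropyl-2-methylcyclopent-1-en-1-olate, not isolated | [Li+].[O-]C1=C(C)CC[C@@H]1C(C)C | intermediate
8 | (5R)-5-isopropyl-2-methylcyclopent-1-en-1-yl pivalate (C3a=C8a olefin of the key step) | CC(C)(C)C(=O)OC1=C(C)CC[C@@H]1C(C)C | intermediate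
9 | cyclopentane-1,3-dione | O=C1CCC(=O)C1 | starting material
10 | cyclobutanol photoadduct, not isolated: C3a–C4 and C8–C8a made, C4–C8 still intact; C4 hydroxyl, C7 ketone, C3a pivalate, C8a methyl and C3 isopropyl on one face of the cyclopentane; cyclobutane cis-fused to both five-membered rings, drawn as the cis-anti-cis isomer | O=C1CC[C@]2(O)[C@H]1[C@@]3(C)CC[C@H](C(C)C)[C@@]23OC(=O)C(C)(C)C | intermediate
11 | (3R,3aS,8aR)-3-isopropyl-8a-methyl-4,7-dioxodecahydroazulen-3a-yl pivalate (cis ring fusion; pivalate, methyl and isopropyl all β) | O=C1C[C@@]2(C)CC[C@H](C(C)C)[C@@]2(OC(=O)C(C)(C)C)C(=O)CC1 | intermediate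
12 | (3R,3aS,8aR)-7,7-(ethylenedioxy)-3-isopropyl-8a-methyl-4-oxodecahydroazulen-3a-yl pivalate (C7 dioxolane) | O1CCOC12C[C@@]3(C)CC[C@H](C(C)C)[C@@]3(OC(=O)C(C)(C)C)C(=O)CC2 | intermediate
13 | potassium C4–C5 enolate of 12, not isolated | O1CCOC12C[C@@]3(C)CC[C@H](C(C)C)[C@@]3(OC(=O)C(C)(C)C)C([O-])=CC2.[K+] | intermediate
14 | C4 enol triflate of 12 (C4=C5 double bond, C7 dioxolane, C3a pivalate) | O1CCOC12C[C@@]3(C)CC[C@H](C(C)C)[C@@]3(OC(=O)C(C)(C)C)C(OS(=O)(=O)C(F)(F)F)=CC2 | intermediate
15 | (3R,3aS,8aR)-7,7-(ethylenedioxy)-3-isopropyl-8a-methyldecahydroazulen-3a-yl pivalate | O1CCOC12C[C@@]3(C)CC[C@H](C(C)C)[C@@]3(OC(=O)C(C)(C)C)CCC2 | intermediate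
16 | (3R,3aS,8aR)-3-isopropyl-8a-methyl-7-oxodecahydroazulen-3a-yl pivalate | O=C1C[C@@]2(C)CC[C@H](C(C)C)[C@@]2(OC(=O)C(C)(C)C)CCC1 | intermediate
17 | lithium C6–C7 enolate of 16, not isolated | [Li+].[O-]C=1C[C@@]2(C)CC[C@H](C(C)C)[C@@]2(OC(=O)C(C)(C)C)CCC1 | intermediate
18 | (3R,3aS,8aR)-3-isopropyl-6,8a-dimethyl-7-oxodecahydroazulen-3a-yl pivalate, both C6 epimers | O=C1C[C@@]2(C)CC[C@H](C(C)C)[C@@]2(OC(=O)C(C)(C)C)CCC1C | intermediate
19 | trimethylsilyl enol ether of 18 (C6=C7 double bond, C7 silyloxy, C6 methyl) | CC1=C(O[Si](C)(C)C)C[C@@]2(C)CC[C@H](C(C)C)[C@@]2(OC(=O)C(C)(C)C)CC1 | intermediate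
20 | 6α,7α-epoxide of 19 (epoxide oxygen on the face opposite the C8a methyl, C7 silyloxy β), not isolated | C[Si](C)(C)O[C@]12C[C@@]3(C)CC[C@H](C(C)C)[C@@]3(OC(=O)C(C)(C)C)CC[C@@]1(C)O2 | intermediate
21 | (3R,3aS,6R,8aR)-3-isopropyl-6,8a-dimethyl-7-oxo-6-(trimethylsilyloxy)decahydroazulen-3a-yl pivalate, not isolated | O=C1C[C@@]2(C)CC[C@H](C(C)C)[C@@]2(OC(=O)C(C)(C)C)CC[C@@]1(C)O[Si](C)(C)C | intermediate
22 | (3R,3aS,6R,8aR)-6-hydroxy-3-isopropyl-6,8a-dimethyl-7-oxodecahydroazulen-3a-yl pivalate (C6 hydroxyl α, C6 methyl β) | O=C1C[C@@]2(C)CC[C@H](C(C)C)[C@@]2(OC(=O)C(C)(C)C)CC[C@@]1(C)O | intermediate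
23 | (3R,3aS,6R,7R,8aR)-6,7-dihydroxy-3-isopropyl-6,8a-dimethyldecahydroazulen-3a-yl pivalate (C6 hydroxyl α, C7 hydroxyl β) | O[C@@H]1C[C@@]2(C)CC[C@H](C(C)C)[C@@]2(OC(=O)C(C)(C)C)CC[C@@]1(C)O | intermediate
24 | (3R,3aS,6R,7R,8aR)-3-isopropyl-6,8a-dimethyldecahydroazulene-3a,6,7-triol | O[C@@H]1C[C@@]2(C)CC[C@H](C(C)C)[C@@]2(O)CC[C@@]1(C)O | intermediate
25 | 4-methoxybenzoyl chloride (p-anisoyl chloride) | COc1ccc(C(=O)Cl)cc1 | starting material
26 | (3R,3aS,6R,7R,8aR)-3a,6-dihydroxy-3-isopropyl-6,8a-dimethyldecahydroazulen-7-yl 4-methoxybenzoate | COc1ccc(C(=O)O[C@@H]2C[C@@]3(C)CC[C@H](C(C)C)[C@@]3(O)CC[C@@]2(C)O)cc1 | target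

Total step count: 16.
Longest linear sequence: 16 steps (1 → 26); 9 and 25 are bought and enter in steps 6 and 16.

Steps most likely to fail

1. Step 6. The short-lived excited enol may decay before it meets the hindered tetrasubstituted double bond. The partners may also join head-to-head or on the isopropyl face, and long irradiation may then degrade the diketone by α-cleavage. Fallback, from 8 and 9 back to 11: the hydrogen-bonded enol is replaced by a covalent enone chromophore and the sequence is run in two separate stages. 9 is O-acetylated (AcCl, pyridine, CH2Cl2) to 3-oxocyclopent-1-en-1-yl acetate F1. Irradiation of F1 with 8 (λ ≥ 300 nm, CH2Cl2) is then an ordinary enone–olefin [2+2] cycloaddition and should give the isolable cyclobutyl acetate photoadduct F2. K2CO3 in MeOH removes the acetate while the tertiary pivalate resists methanolysis, and the alkoxide of 10 opens by retro-aldol to 11.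

2. Step 13. The peracid may attack the β face, or both faces, if the seven-membered ring folds so that the five-membered ring screens the α face. The directed reduction would then copy the error to C7, and any C7=C8 enol ether from step 12 would add regioisomers. Fallback, from 19 back to 24: the C6 oxygen is brought in as a nucleophile with inversion, and the face is fixed by reagent delivery from the C3a hydroxyl.
- MeLi (THF, 0 °C) regenerates the tetrasubstituted lithium enolate F3 from 19, and PhNTf2 traps it as the C7 enol triflate F4.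
- Pd(OAc)2, PPh3, HCO2H and Bu3N (DMF, 60 °C) reduce F4 to the C6=C7 olefin pivalate F5.
- LiAlH4 (THF, reflux) frees the C3a alcohol, giving the bishomoallylic alkenol F6.
- VO(acac)2 and t-BuOOH (CH2Cl2) deliver oxygen from the C3a hydroxyl to the β face, giving the 6β,7β-epoxy alcohol F7.
- Dilute HClO4 in THF/H2O opens F7 at the tertiary C6 with inversion, so that the C6 hydroxyl enters α and the C7 oxygen stays β, which is triol 24.

3. Step 9. Hydrogenolysis of the hindered enol triflate may stall or be overtaken by S–O cleavage back to ketone 12, and triflic acid may strip the ketal if the buffer is slow. Fallback, from 12 back to 15 by Barton–McCombie deoxygenation: NaBH4 (MeOH, 0 °C) reduces the C4 ketone to the C4 alcohol F8 (either epimer serves). 1,1'-Thiocarbonyldiimidazole with 4-(dimethylamino)pyridine (toluene, 90 °C) converts F8 under base-free conditions, which avoid acyl migration, into the C4 imidazole-1-carbothioate F9. Bu3SnH with azobis(isobutyronitrile) (toluene, reflux) then replaces the C4 oxygen by hydrogen and gives 15.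

Further compounds
F1 | step 6 | 3-oxocyclopent-1-en-1-yl acetate | CC(=O)OC1=CC(=O)CC1
F2 | step 6 | cyclobutyl acetate photoadduct (O-acetate of 10 at C4, C3a pivalate, drawn cis-anti-cis) | O=C1CC[C@]2(OC(C)=O)[C@H]1[C@@]3(C)CC[C@H](C(C)C)[C@@]23OC(=O)C(C)(C)C
F3 | step 13 | lithium enolate of 18 with the C6=C7 double bond | CC1=C([O-])C[C@@]2(C)CC[C@H](C(C)C)[C@@]2(OC(=O)C(C)(C)C)CC1.[Li+]
F4 | step 13 | C7 enol triflate of 18 (C6=C7, C6 methyl) | CC1=C(OS(=O)(=O)C(F)(F)F)C[C@@]2(C)CC[C@H](C(C)C)[C@@]2(OC(=O)C(C)(C)C)CC1
F5 | step 13 | (3R,3aS,8aR)-3-isopropyl-6,8a-dimethyl-2,3,4,5,8,8a-hexahydroazulen-3a(1H)-yl pivalate (C6=C7 olefin) | CC1=CC[C@@]2(C)CC[C@H](C(C)C)[C@@]2(OC(=O)C(C)(C)C)CC1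
F6 | step 13 | (3R,3aS,8aR)-3-isopropyl-6,8a-dimethyl-2,3,4,5,8,8a-hexahydroazulen-3a(1H)-ol | CC1=CC[C@@]2(C)CC[C@H](C(C)C)[C@@]2(O)CC1
F7 | step 13 | 6β,7β-epoxide of F6 (epoxide oxygen on the face of the C3a hydroxyl and the C8a methyl) | C[C@@]12O[C@@H]1C[C@@]3(C)CC[C@H](C(C)C)[C@@]3(O)CC2
F8 | step 9 | (3R,3aS,8aR)-7,7-(ethylenedioxy)-4-hydroxy-3-isopropyl-8a-methyldecahydroazulen-3a-yl pivalate, either C4 epimer | O1CCOC12C[C@@]3(C)CC[C@H](C(C)C)[C@@]3(OC(=O)C(C)(C)C)C(O)CC2
F9 | step 9 | O-(C4) imidazole-1-carbothioate of F8 | O1CCOC12C[C@@]3(C)CC[C@H](C(C)C)[C@@]3(OC(=O)C(C)(C)C)C(OC(=S)n4ccnc4)CC2
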